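Ring A of each half is made by a [3+3] annulation (triterpenoid numbering): a three-carbon aldehyde unit (C1–C3) is stitched across C10 and C4 of the ring B enone (S)-3-methyl-4-isopropenylcyclohex-2-enone, whose ring B, C4 with its methyls, C25 and the C5 stereocentre come from (+)-verbenone. The key step exploits that C10 is the enone β-carbon and C4 the inner carbon of the C5 isopropenyl group: in one flask a copper-mediated 1,4-addition forms C1–C10 anti to the isopropenyl group, the enolate is alkylated at C9, the aldehyde is unmasked and iron-hydride hydrogen-atom transfer turns C4 into a tertiary radical that closes C3–C4. Kolbe homocoupling of two such halves (C11–C12) and mono-methylenation complete the target.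

Key step: step 4

**Remark.** Atoms carry triterpenoid numbers (ring A: C1–C5 and C10; ring B: C5–C10; C11–C12 is the two-carbon link). (1R,5R)-(+)-Verbenone is taken as a commercial chiral-pool material. The key step is a telescoped one-flask sequence in which the crude intermediates are carried on without isolation, not a single-reagent cascade.

Step 1
Reactants: 1 (1R,5R)-(+)-verbenone; 2 thiophenol
Product: 3 (1R,4R,5S)-4,6,6-trimethyl-4-(phenylsulfanyl)bicyclo[3.1.1]heptan-2-one
Conditions: Et3N (0.1 equiv), MeOH, 23 °C
Reagents that add atoms: thiophenol, Sc1ccccc1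
Why: Base-catalysed thia-Michael addition in which the thiolate attacks C10 from the face opposite the gem-dimethyl bridge; the temporary sulfide saturates the enone so that only the cyclobutane bond alpha to the carbonyl can break in step 2.

Step 2
Reactants: 3 (1R,4R,5S)-4,6,6-trimethyl-4-(phenylsulfanyl)bicyclo[3.1.1]heptan-2-one; 4 acetic anhydride
Product: 5 (4S,5R)-5-methyl-5-(phenylsulfanyl)-4-(prop-1-en-2-yl)cyclohex-1-en-1-yl acetate
Conditions: BF3·OEt2, Zn(OAc)2, Ac2O, 0 to 23 °C
Reagents that add atoms: acetic anhydride, CC(=O)OC(C)=O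
Why: Lewis-acid activation of the saturated C8 ketone lets the strained C7–C4 bond break heterolytically to the C7=C8 enol acetate and a tertiary C4 cation that loses a proton to the isopropenyl group (cyclobutane fragmentation known for pinan-2-one-type ketones); C5 is untouched.

Step 3
Reactants: 5 (4S,5R)-5-methyl-5-(phenylsulfanyl)-4-(prop-1-en-2-yl)cyclohex-1-en-1-yl acetate
Product: 6 (4S)-3-methyl-4-(prop-1-en-2-yl)cyclohex-2-en-1-one
Conditions: K2CO3, MeOH, 0 °C; then MeI
Reagents that add atoms: none
Why: Methanolysis of the enol acetate gives the ketone, whose E1cB retro-thia-Michael elimination regenerates the C9=C10 enone while iodomethane traps the thiolate and makes the elimination irreversible; the C5 stereocentre is not involved.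

Step 4
Reactants: 6 (4S)-3-methyl-4-(prop-1-en-2-yl)cyclohex-2-en-1-one; 7 2-(2-bromoethyl)-1,3-dioxolane; 8 methyl bromoacetate
Product: 12 methyl 2-[(1R,4aR,6S,8aS)-6-hydroxy-5,5,8a-trimethyl-2-oxodecahydronaphthalen-1-yl]acetate, via bromomagnesium enolate 9 (not isolated), via acetal keto ester 10 (not isolated), via keto ester aldehyde 11 (not isolated)
Conditions: i) 7, Mg, THF, 25 °C; then CuBr·SMe2 (0.2 equiv), 6, −78 to −30 °C; ii) DMPU, 8, −30 to 0 °C; iii) 1 M HCl, 23 °C; iv) organic phase concentrated, then EtOH, Fe(acac)3 (0.5 equiv), PhSiH3, 60 °C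
Reagents that add atoms: 2-(2-bromoethyl)-1,3-dioxolane (as its Grignard reagent), BrCCC1OCCO1; methyl bromoacetate, COC(=O)CBr; water, O
Why: The copper-catalysed 1,4-addition of the Grignard reagent forms C1–C10 and the bromomagnesium enolate 9, which is C-alkylated at C9 by 8 (tandem conjugate addition–enolate alkylation), and aqueous acid then frees the C3 aldehyde 11. Fe(acac)3/PhSiH3 transfers a hydrogen atom to the CH2 terminus of the isopropenyl group (Markovnikov), the tertiary C4 radical adds to the aldehyde carbon C3 and the alkoxy radical is reduced to the alcohol; the closest known reaction types are the three-component enone coupling and the metal-hydride hydrogen-atom-transfer radical cyclisation of an alkene onto a carbonyl group. Ring A closes by 6-exo-trig radical addition to C=O through a chair transition state in which C1 and C4 are trans-diequatorial on ring B, which gives the trans-decalin. C10 is set by cuprate attack anti to the isopropenyl group at C5, C9 ends equatorial (alkylation trans to the C1 chain, and epimerisable alpha to the ketone), and C3 should carry the equatorial (3β) oxygen because the reversible radical addition passes through the chair with the C–O bond pseudo-equatorial. The step needs hydrogen-atom transfer at the only alkene present and addition to the aldehyde instead of the C8 ketone or the ester, which the unstrained six-membered closure secures against a bridged five-membered one. Alkylating C9 before the aldehyde is unmasked also blocks the competing intramolecular aldol of C9 onto C3.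

Step 5
Reactants: 12 methyl 2-[(1R,4aR,6S,8aS)-6-hydroxy-5,5,8a-trimethyl-2-oxodecahydronaphthalen-1-yl]acetate
Product: 13 2-[(1R,4aR,6S,8aS)-6-hydroxy-5,5,8a-trimethyl-2-oxodecahydronaphthalen-1-yl]acetic acid
Conditions: LiOH, THF/H2O, 23 °C; then 1 M HCl
Reagents that add atoms: lithium hydroxide, [Li+].[OH-]
Why: Saponification of the methyl ester; the basic medium also equilibrates C9 to the equatorial (natural) configuration.

Step 6
Reactants: 13 2-[(1R,4aR,6S,8aS)-6-hydroxy-5,5,8a-trimethyl-2-oxodecahydronaphthalen-1-yl]acetic acid (two molecules per molecule of product)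
Product: 14 (1R,1′R,4aR,4a′R,6S,6′S,8aS,8a′S)-1,1′-(ethane-1,2-diyl)bis(6-hydroxy-5,5,8a-trimethyloctahydronaphthalen-2(1H)-one)
Conditions: Pt electrodes, undivided cell, MeOH, NaOMe (0.1 equiv), constant current, 40 °C
Reagents that add atoms: second molecule of acid 13, OC(=O)C[C@H]1C(=O)CC[C@H]2C(C)(C)[C@@H](O)CC[C@]12C
Why: Kolbe anodic decarboxylation of the carboxylate of 13 generates the primary C11 radical, and the homocoupling of two such radicals (a union of two carbons of like polarity, a known dimerisation for gamma-keto acids) forms C11–C12 and the C2-symmetric diketone from two molecules of 13 without touching a stereocentre.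

Step 7
Reactants: 14 (1R,1′R,4aR,4a′R,6S,6′S,8aS,8a′S)-1,1′-(ethane-1,2-diyl)bis(6-hydroxy-5,5,8a-trimethyloctahydronaphthalen-2(1H)-one); 15 methyltriphenylphosphonium bromide
Product: 16 26-nor-8-oxo-alpha-onocerin
Conditions: Ph3PCH3Br (1.0 equiv), KOtBu (1.0 equiv), THF, 0 to 40 °C; recovered 14 recycled
Reagents that add atoms: methyltriphenylphosphonium bromide, C[P+](c1ccccc1)(c1ccccc1)c1ccccc1.[Br-]
Why: Wittig methylenation of one of the two equivalent, remote C8 ketones with a limiting amount of ylide (statistical mono-olefination); the free hydroxyls and the C9 configuration should be unaffected.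

**Compound list**

1 | (1R,5R)-(+)-verbenone, (1R,5R)-4,6,6-trimethylbicyclo[3.1.1]hept-3-en-2-one | CC1=CC(=O)[C@@H]2C[C@H]1C2(C)C | starting material
2 | thiophenol | Sc1ccccc1 | starting material
3 | (1R,4R,5S)-4,6,6-trimethyl-4-(phenylsulfanyl)bicyclo[3.1.1]heptan-2-one | C[C@@]1(Sc2ccccc2)CC(=O)[C@@H]3C[C@H]1C3(C)C | intermediate
4 | acetic anhydride | CC(=O)OC(C)=O | starting material
5 | (4S,5R)-5-methyl-5-(phenylsulfanyl)-4-(prop-1-en-2-yl)cyclohex-1-en-1-yl acetate | CC(=O)OC1=CC[C@@H](C(C)=C)[C@](C)(Sc2ccccc2)C1 | intermediate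
6 | (4S)-3-methyl-4-(prop-1-en-2-yl)cyclohex-2-en-1-one | O=C1CC[C@@H](C(C)=C)C(C)=C1 | intermediate
7 | 2-(2-bromoethyl)-1,3-dioxolane | BrCCC1OCCO1 | starting material
8 | methyl bromoacetate | COC(=O)CBr | starting material
9 | bromomagnesium (3S,4S)-3-[2-(1,3-dioxolan-2-yl)ethyl]-3-methyl-4-(prop-1-en-2-yl)cyclohex-1-en-1-olate | Br[Mg]OC1=C[C@@](C)(CCC2OCCO2)[C@H](C(C)=C)CC1 | intermediate
10 | methyl 2-[(1R,2S,3S)-2-[2-(1,3-dioxolan-2-yl)ethyl]-2-methyl-6-oxo-3-(prop-1-en-2-yl)cyclohexyl]acetate | COC(=O)C[C@H]1C(=O)CC[C@@H](C(C)=C)[C@]1(C)CCC2OCCO2 | intermediate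
11 | methyl 2-[(1R,2S,3S)-2-methyl-6-oxo-2-(3-oxopropyl)-3-(prop-1-en-2-yl)cyclohexyl]acetate | COC(=O)C[C@H]1C(=O)CC[C@@H](C(C)=C)[C@]1(C)CCC=O | intermediate
12 | methyl 2-[(1R,4aR,6S,8aS)-6-hydroxy-5,5,8a-trimethyl-2-oxodecahydronaphthalen-1-yl]acetate | COC(=O)C[C@H]1C(=O)CC[C@H]2C(C)(C)[C@@H](O)CC[C@]12C | intermediate
13 | 2-[(1R,4aR,6S,8aS)-6-hydroxy-5,5,8a-trimethyl-2-oxodecahydronaphthalen-1-yl]acetic acid | OC(=O)C[C@H]1C(=O)CC[C@H]2C(C)(C)[C@@H](O)CC[C@]12C | intermediate
14 | (1R,1′R,4aR,4a′R,6S,6′S,8aS,8a′S)-1,1′-(ethane-1,2-diyl)bis(6-hydroxy-5,5,8a-trimethyloctahydronaphthalen-2(1H)-one) | O=C1CC[C@H]2C(C)(C)[C@@H](O)CC[C@]2(C)[C@H]1CC[C@H]1C(=O)CC[C@H]2C(C)(C)[C@@H](O)CC[C@]12C | intermediate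
15 | methyltriphenylphosphonium bromide | C[P+](c1ccccc1)(c1ccccc1)c1ccccc1.[Br-] | starting material
16 | 26-nor-8-oxo-alpha-onocerin | C=C1CC[C@H]2C(C)(C)[C@@H](O)CC[C@]2(C)[C@H]1CC[C@H]1C(=O)CC[C@H]2C(C)(C)[C@@H](O)CC[C@]12C | target

**Total step count:** 7. **Longest linear sequence:** 7.

**Steps most likely to fail**

Step 4 (key step). The magnesium enolate may exchange protons before C-alkylation, so C9 regiocontrol is lost. The freed aldehyde may be reduced by the hydrosilane or undergo aldol reaction. The radical addition to the aldehyde may show poor facial control at C3. The fallback sets out from 6 and returns at 12. Conjugate addition with alkylation and the acid hydrolysis are run as separate, isolated operations to give 10 and then 11. Markovnikov addition of HBr to the isopropenyl group (HBr, CH2Cl2, −40 °C) gives methyl 2-[(1R,2R,3R)-3-(2-bromopropan-2-yl)-2-methyl-6-oxo-2-(3-oxopropyl)cyclohexyl]acetate F1. Bromine abstraction with Bu3SnH/AIBN (benzene, 80 °C, slow addition) generates the same C4 radical by halogen-atom abstraction instead of hydrogen-atom transfer. The known 6-exo cyclisation of an alkyl radical onto an aldehyde then closes ring A to 12.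

Step 2. The Lewis acid may trigger retro-Michael loss of thiophenol, acylation at sulfur, or sulfur participation after a hydride shift to the C4 cation, eroding C5. The fallback sets out from 3 and returns at 6 through a sulfone relay. Oxidation (mCPBA, CH2Cl2, 0 °C) gives (1R,4R,5S)-4-(benzenesulfonyl)-4,6,6-trimethylbicyclo[3.1.1]heptan-2-one F2, whose sulfone neither coordinates the Lewis acid nor participates as a neighbouring group. The same acetylative cyclobutane cleavage gives (4S,5R)-5-(benzenesulfonyl)-5-methyl-4-(prop-1-en-2-yl)cyclohex-1-en-1-yl acetate F3. K2CO3 in MeOH then cleaves the acetate and expels benzenesulfinate irreversibly (no thiolate trap needed) to give 6.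

Step 6. The anodic radical may be over-oxidised to a cation (non-Kolbe products), or may disproportionate instead of dimerising. The fallback sets out from 13 and returns at 14 by a different C11–C12 construction. Oxidative decarboxylation (Pb(OAc)4, Cu(OAc)2, pyridine, benzene, 80 °C) gives the exocyclic enone (4aR,6S,8aS)-6-hydroxy-5,5,8a-trimethyl-1-methylideneoctahydronaphthalen-2(1H)-one F4. Reductive hydrodimerisation of two molecules of this enone (SmI2, HMPA, t-BuOH, THF, −78 °C) joins the two β-carbons, a union of two like-polarity centres, and protonation of the two enolates at C9 gives 14.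

**Further compounds**

F1 | step 4 | methyl 2-[(1R,2R,3R)-3-(2-bromopropan-2-yl)-2-methyl-6-oxo-2-(3-oxopropyl)cyclohexyl]acetate | COC(=O)C[C@H]1C(=O)CC[C@@H](C(C)(C)Br)[C@]1(C)CCC=O
F2 | step 2 | (1R,4R,5S)-4-(benzenesulfonyl)-4,6,6-trimethylbicyclo[3.1.1]heptan-2-one | C[C@@]1(S(=O)(=O)c2ccccc2)CC(=O)[C@@H]3C[C@H]1C3(C)C
F3 | step 2 | (4S,5R)-5-(benzenesulfonyl)-5-methyl-4-(prop-1-en-2-yl)cyclohex-1-en-1-yl acetate | CC(=O)OC1=CC[C@@H](C(C)=C)[C@](C)(S(=O)(=O)c2ccccc2)C1
F4 | step 6 | (4aR,6S,8aS)-6-hydroxy-5,5,8a-trimethyl-1-methylideneoctahydronaphthalen-2(1H)-one | C=C1C(=O)CC[C@H]2C(C)(C)[C@@H](O)CC[C@]12C
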